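If the Z lost in a flask goes with the G charged, in a pseudo-first-order view of Z, one figure can travel between runs: the reach, the natural logarithm of Z charged over Z left at 20 min, divided by the molarity of G charged.

| flask | Z | X | G | remark | time |
|---|---|---|---|---|---|
| Saturday's | 0.50 M | 0.10 M | 1 mol% | run made earlier |  |
| Thursday's | 0.50 M | 0.22 M | 1 mol% | run made earlier |  |
| Wednesday's | 1 M | 0.15 M | 1 mol% | run made earlier |  |
| flask | 0.50 M | 0.150 M | 1 mol% |  | 20 min |

| run | time / min | D / % | Z / % |
|---|---|---|---|
| Saturday's | 1.50 | 4.4 | 99.0 |
| Saturday's | 3.00 | 5.3 | 96.8 |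
| Saturday's | 6.00 | 13.0 | 86.5 |
| Saturday's | 10.0 | 29.8 | 70.7 |
| Saturday's | 20.0 | 55.0 | 42.7 |
| Thursday's | 2.00 | 2.0 | 97.0 |
| Thursday's | 5.00 | 11.5 | 89.8 |
| Thursday's | 10.0 | 27.1 | 73.0 |
| Thursday's | 15.0 | 40.3 | 60.1 |
| Thursday's | 20.0 | 52.6 | 47.0 |
| Wednesday's | 2.00 | 7.7 | 91.6 |
| Wednesday's | 5.00 | 26.9 | 72.7 |
| Wednesday's | 10.0 | 57.7 | 41.7 |
| Wednesday's | 15.0 | 72.3 | 26.9 |
| Wednesday's | 20.0 | 84.9 | 17.6 |

(each reading ± 1 percentage point)

- the average divides the monomer in chains by the number of chains begun, living and dead together
- the earlier runs do not show the number of chains; that part of a forecast is a guess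

1. average number of monomer units in a chain (chains begun, living or dead) at 20 min
2. part of the Z that has reacted at 20 min

1. Turning X: from Saturday's run to Thursday's, X goes from 0.10 M to 0.22 M with Z and G held, and the reach read from the last readings falls from 170 /M to 151 /M, so in these two runs more X goes with a slightly smaller loss of Z.

2. Placing the flask: straight interpolation in X gives 162 /M for the flask's reach, its logarithm of Z charged over Z left per molarity of G charged.

3. Turning Z and G together: Wednesday's run has the flask's X with Z and G both twice the flask's, and its reach reads 174 /M, to be set beside the interpolated 162 /M.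

4. First round: the flask's G charge and its reach put 55.6% of the Z as reacted.

5. Second round: that answer goes back in. One chain per G charged, a guess since no run counts chains, gives 55.6 units per chain, and any G left unused raises it.

The forecast differs, with 54.5% reacted and an average of 3 units per chain, and says of the chains: “This is a guess, so the range is wide.”

The flask gives 54.3% reacted and an average of 60.9.

    Z + G → L + D (k = 0.327 /M/min)
    Z + L → D + L, rate k2*[L]*[Z] (k = 13.4 /M/min)
    L + X → J (k = 0.123 /M/min)
    G + D → E (k = 0.0781 /M/min)

At 20.0 min the flask keeps 7.3% of its G and 99.3% of its X, and its chains begun, L and J together, come to 0.00446 M on 0.00500 M of G charged, and the reckoned 55.6 lies under the flask's average. The same reach on the neighbour charged with 0.25 mol% of G, the other charges and the time held, gives 18.4% reacted and, put back, 73.6 units per chain; that neighbour shows 18.5% reacted and an average of 78.2.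

The readings are simulated with constants of no real substance; scatter was added.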